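The runs stem from a simulated flask with constants of no real substance; scatter was added.

To rank these four flasks, the quantity carried is the first-order half-life of E once L is used up.

| flask | L | Z | temperature | remark | time |
|---|---|---|---|---|---|
| ash | 0.12 M | 0.25 M | 20 °C | run made earlier |  |
| cedar | 0.19 M | 0.25 M | 42 °C | run made earlier |  |
| Tuesday's | 0.25 M | 0.250 M | 10 °C |  | 6.0 h |
| Saturday's | 0.25 M | 0.250 M | 30 °C |  | 6.0 h |
| Thursday's | 0.25 M | 0.250 M |  | at 50 °C until 2.0 h, from then on at 10 °C | 6.0 h |
| Friday's | 0.25 M | 0.250 M | 50 °C |  | 6.0 h |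

| ash: time / h | ash: E / % | cedar: time / min | cedar: E / % |
|---|---|---|---|
| 0.200 | 18.8 | 4.00 | 48.0 |
| 0.667 | 44.9 | 12.0 | 65.6 |
| 1.00 | 53.5 | 20.0 | 62.9 |
| 1.50 | 61.2 | 30.0 | 58.5 |
| 2.50 | 65.5 | 50.0 | 50.5 |
| 3.00 | 65.5 | 60.0 | 46.1 |

(readings scatter by 0.5 percentage points)

- what may be going on: L -> E; L -> G; E -> Q; L + Z -> J

- which flask leads in amount of E, in percent of the L charged ("all alike" within 1.5 percentage points) (Tuesday's / Saturday's / Thursday's / Friday's / all alike)
- how much E is there at the end, in percent of the L charged: Tuesday's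
- how much E is there at the end, in percent of the L charged: Saturday's
- how much E is there at the end, in percent of the L charged: Thursday's
- how much E is there at the end, in percent of the L charged: Friday's

In the cedar run, E fell from 62.9% at 20.0 min to 46.1% at 60.0 min, which reads as a half-life of 1.49 h at 42 °C, the time in which E halves. Time divided by this half-life counts the halvings E undergoes. A stay of 6.0 h is longer and holds 4.03 halvings at that temperature, while a stay of 2.0 h holds 1.34. In the ash run, E read 65.5% at 2.50 h and 65.5% at 3.00 h, so at 20 °C these readings show no fall of E beyond the scatter of 0.5 percentage points. Friday's runs hotter than cedar, and so does the first stretch of Thursday's, Saturday's runs hotter than ash but colder than cedar, and Tuesday's runs colder than ash. This reckoning therefore commits to Tuesday's as the leader and puts no figures on the flasks.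

The forecast also names Tuesday's, with 59% there, 41% in Saturday's, 6% in Thursday's and 0.05% in Friday's, on the ground that “E loss is assumed steeper”.

The flasks give 60.8% in Tuesday's, 40.3% in Saturday's, 5.81% in Thursday's and 0.0385% in Friday's, so Tuesday's leads.

    L → E (k = 0.440 min⁻¹, Ea = 84.0 kJ mol⁻¹)
    L → G (k = 0.140 min⁻¹, Ea = 104 kJ mol⁻¹)
    E → Q (k = 0.0210 min⁻¹, Ea = 102 kJ mol⁻¹)
    L + Z → J (k = 0.150 M⁻¹ min⁻¹, Ea = 52.0 kJ mol⁻¹)
    (constants at 50 °C)

In Thursday's, L stood at 0% by 2.00 h at 50 °C, and E, whose half-life by the loss to Q at 0.0188 h was 0.55 h, shorter than the cedar reading, stood at 5.95%. At 10 °C its half-life of 120 h at 6.00 h was longer than the whole time, and E ended at 5.81%. In Saturday's, at 30 °C with L at 0% by 3.00 h, E went from 54.9% to 40.3% at 6.00 h, which is 0.446 of a halving and a half-life of 6.73 h, longer than the 1.49 h read in cedar at 42 °C.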